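**Retrosynthetic overview**
1. Target 18 ← acetylation of diol 17 ← desilylation and 1,2-reduction of enone 15, which holds C7 one oxidation level higher.
2. Enabling feature: ring B has oxygen on C7, a methyl on C8 and the C8=C9 alkene beside quaternary C10. It is a masked 2-methylcyclohex-2-enone whose carbonyl carbon C7 is 1,3 to C5 and 1,5 to C9, and C5–C10 is the bond shared by rings A and B.
3. Key disconnection: C8=C9 (aldol condensation) and C5–C10 (Michael addition) of open-chain keto-enone 13. Ring A closes first, ring B second, in one flask.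
4. 13 ← cross-metathesis with ethyl vinyl ketone (C6–C8, C17) ← catalytic asymmetric reverse prenylation (C4, C5, gem-dimethyl; sets C3) ← hydroformylation (C3) ← crotyl addition (C10, C20, C1, C2) to the C9 aldehyde from (S)-citronellol (C9, C11–C16).
5. Stereochemistry: C13 bought, C3 by catalysis, C5 and C10 relayed from C3 in the key step, C7 from the bicycle by hydride delivery.

Key step: step 9

Remark: atoms are named by the labdane numbering of the target (ring A C1–C5 and C10, ring B C5–C10, side chain C11–C16, C17 on C8, C20 on C10). Compounds 6, 7, 8, 10, 11 and 13 are carried as mixtures at the future C10 (6 also at C9); step 9 turns this center into a planar enolate, so it is left undefined in their SMILES.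

Step 1
Reactants: 1 (S)-citronellol
Product: 2 tert-butyl{[(3S)-3,7-dimethyloct-6-en-1-yl]oxy}dimethylsilane
Conditions: TBSCl, imidazole, DMF, 0 °C → rt
Reagents that add atoms: tert-butyldimethylsilyl chloride, CC(C)(C)[Si](C)(C)Cl
Why: Imidazole-promoted silyl ether formation masks the primary C15 hydroxyl for the organometallic, oxidative and basic steps and touches no stereocenter.

Step 2
Reactants: 2 tert-butyl{[(3S)-3,7-dimethyloct-6-en-1-yl]oxy}dimethylsilane
Product: 4 (4S)-6-[(tert-butyldimethylsilyl)oxy]-4-methylhexanal, via secondary ozonide 3 (not isolated)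
Conditions: O3, CH2Cl2, −78 °C; then PPh3, −78 °C → rt
Reagents that add atoms: ozone, [O-][O+]=O
Why: Ozonolysis with reductive work-up cleaves the only alkene to the aldehyde that becomes C9, and the C13 stereocenter, which is not α to the new carbonyl, cannot epimerise.

Step 3
Reactants: 4 (4S)-6-[(tert-butyldimethylsilyl)oxy]-4-methylhexanal; 5 crotylmagnesium chloride
Product: 6 (7S)-9-[(tert-butyldimethylsilyl)oxy]-3,7-dimethylnon-1-en-4-ol (mixture at C3 and C4 of this chain)
Conditions: THF, −78 → 0 °C; aq. NH4Cl
Reagents that add atoms: none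
Why: Grignard addition of the crotyl reagent through its γ-carbon (allylic transposition) gives the branched homoallylic alcohol with C10, its methyl C20 and the vinyl group C1=C2; the diastereomer mixture is of no consequence because C9 is oxidised next and C10 becomes an enolate carbon in step 9.

Step 4
Reactants: 6 (7S)-9-[(tert-butyldimethylsilyl)oxy]-3,7-dimethylnon-1-en-4-ol
Product: 7 (7S)-9-[(tert-butyldimethylsilyl)oxy]-3,7-dimethylnon-1-en-4-one (both C3 epimers)
Conditions: Dess–Martin periodinane, pyridine, CH2Cl2, 0 °C → rt
Reagents that add atoms: none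
Why: Dess–Martin oxidation under pyridine buffering should give the β,γ-unsaturated ketone without moving the alkene into conjugation.

Step 5
Reactants: 7 (7S)-9-[(tert-butyldimethylsilyl)oxy]-3,7-dimethylnon-1-en-4-one
Product: 8 (8S)-10-[(tert-butyldimethylsilyl)oxy]-4,8-dimethyl-5-oxodecanal (both C4 epimers)
Conditions: Rh(acac)(CO)2 (1 mol %), Xantphos (2 mol %), CO/H2 (1:1, 10 bar), toluene, 60 °C
Reagents that add atoms: carbon monoxide, [C-]#[O+]
Why: Rhodium-catalysed hydroformylation with a wide-bite-angle bisphosphine places the formyl group on the terminal carbon (the branch at C10 reinforces this) and so adds C3 as an aldehyde under neutral conditions.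

Step 6
Reactants: 8 (8S)-10-[(tert-butyldimethylsilyl)oxy]-4,8-dimethyl-5-oxodecanal; 9 3-methylbuta-1,2-diene
Product: 10 (3S,10S)-1-[(tert-butyldimethylsilyl)oxy]-10-hydroxy-3,7,11,11-tetramethyltridec-12-en-6-one (both C7 epimers)
Conditions: [Ir(cod)Cl]2 (2.5 mol %), SEGPHOS (5 mol %, the antipode that gives the 10S alcohol, to be fixed on a test scale), 4-cyano-3-nitrobenzoic acid (10 mol %), Cs2CO3 (20 mol %), i-PrOH (2 equiv), THF, 45 °C
Reagents that add atoms: none
Why: Iridium-catalysed transfer-hydrogenative carbonyl reverse prenylation: isopropanol-driven hydrometalation of the allene gives a 1,1-dimethylallyl iridium species that adds through its substituted terminus to the aldehyde and not to the ketone, and the chiral bisphosphine on the cyclometalated iridium benzoate selects the aldehyde face and sets C3 as S.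

Step 7
Reactants: 10 (3S,10S)-1-[(tert-butyldimethylsilyl)oxy]-10-hydroxy-3,7,11,11-tetramethyltridec-12-en-6-one
Product: 11 (3S,10S)-1-[(tert-butyldimethylsilyl)oxy]-10-methoxy-3,7,11,11-tetramethyltridec-12-en-6-one (both C7 epimers)
Conditions: MeOTf, 2,6-di-tert-butyl-4-methylpyridine, CH2Cl2, 0 °C → rt
Reagents that add atoms: methyl trifluoromethanesulfonate, COS(=O)(=O)C(F)(F)F
Why: O-Alkylation with methyl triflate buffered by a hindered pyridine methylates the neopentyl-type secondary alcohol without forming the enolate of the C9 ketone and leaves the configuration at C3 untouched.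

Step 8
Reactants: 11 (3S,10S)-1-[(tert-butyldimethylsilyl)oxy]-10-methoxy-3,7,11,11-tetramethyltridec-12-en-6-one; 12 pent-1-en-3-one
Product: 13 (4E,7S,14S)-16-[(tert-butyldimethylsilyl)oxy]-7-methoxy-6,6,10,14-tetramethylhexadec-4-ene-3,11-dione (both C10 epimers)
Conditions: second-generation Hoveyda–Grubbs catalyst (5 mol %), 12 (4 equiv), toluene, 70 °C
Reagents that add atoms: none
Why: Olefin cross-metathesis: the vinyl group on the quaternary carbon cannot homodimerise and should couple with the excess electron-poor partner to the thermodynamically preferred E-enone.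

Step 9
Reactants: 13 (4E,7S,14S)-16-[(tert-butyldimethylsilyl)oxy]-7-methoxy-6,6,10,14-tetramethylhexadec-4-ene-3,11-dione
Product: 15 (3S,5R,10S,13S)-15-[(tert-butyldimethylsilyl)oxy]-3-methoxylabd-8-en-7-one, via ring A diketone 14 (not isolated)
Conditions: KOt-Bu (0.3 equiv), THF/t-BuOH (5:1), 0.02 M, −20 → 0 °C; then AcOH (1.5 equiv), pyrrolidine (1.2 equiv), 60 °C; aq. NH4Cl
Reagents that add atoms: none
Why: Catalytic tert-butoxide equilibrates the ketone enolates, and only the tetrasubstituted C10 enolate of the C9 ketone has a productive path: it adds to C5 of the E-enone (intramolecular Michael addition, 6-(enolexo)-exo-trig, closes ring A) to give diketone 14, while the gem-dimethyl group at C4 blocks γ-deprotonation of the enone and favours the folded chain. Pyrrolidine then forms an enamine only at the unhindered C7 ethyl ketone (the C9 carbonyl now sits beside quaternary C10), its C8 carbon attacks C9 (6-(enolendo)-exo-trig aldol, closes ring B), and loss of water gives the tetrasubstituted C8=C9 enone. The closest known reaction type is the Robinson annulation run in its two classical stages, alkoxide-mediated Michael addition and secondary-amine-mediated aldol condensation of the 1,5-diketone, here with the Michael step intramolecular so that both rings form from an open chain. C5 should be set by 1,3-induction from C3 in a chair-like transition state with the C3 methoxy group and the enone arm both equatorial, and C10 relative to C5 because the enolate carbon C9 with its oxygen and chain takes the equatorial site and the methyl group the axial one, which leads to the trans ring fusion. The step needs regioselectivity in the aldol (C8 onto C9, not C11 onto C7), which the quaternary C10 secures through the enamine stage, and diastereoselectivity at C5 and C10, where the induction by the small methoxy group is the weaker element and is treated under the risks below.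

Step 10
Reactants: 15 (3S,5R,10S,13S)-15-[(tert-butyldimethylsilyl)oxy]-3-methoxylabd-8-en-7-one
Product: 16 (3S,5R,7S,10S,13S)-15-[(tert-butyldimethylsilyl)oxy]-3-methoxylabd-8-en-7-ol
Conditions: NaBH4, CeCl3·7H2O, MeOH, −78 → −20 °C
Reagents that add atoms: none
Why: Luche 1,2-reduction: the cerium-modified borohydride should attack the enone carbonyl along the axial trajectory from the α face, which carries only the axial C5 hydrogen, and give the equatorial 7β-alcohol.

Step 11
Reactants: 16 (3S,5R,7S,10S,13S)-15-[(tert-butyldimethylsilyl)oxy]-3-methoxylabd-8-en-7-ol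
Product: 17 (3S,5R,7S,10S,13S)-3-methoxylabd-8-ene-7,15-diol
Conditions: Bu4NF, THF, 0 °C → rt
Reagents that add atoms: none
Why: Fluoride-mediated silyl ether cleavage frees the primary C15 alcohol without affecting the allylic alcohol, the methyl ether or the tetrasubstituted alkene.

Step 12
Reactants: 17 (3S,5R,7S,10S,13S)-3-methoxylabd-8-ene-7,15-diol
Product: 18 (3S,5R,7S,10S,13S)-3-methoxylabd-8-ene-7,15-diyl diacetate
Conditions: Ac2O, pyridine, DMAP (cat.), CH2Cl2, rt
Reagents that add atoms: acetic anhydride, CC(=O)OC(C)=O
Why: DMAP-catalysed acylation esterifies the primary C15 and the equatorial allylic C7 hydroxyl with retention at C7 and gives the target.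

**Compound list**
1 | (S)-citronellol, (3S)-3,7-dimethyloct-6-en-1-ol | C[C@@H](CCC=C(C)C)CCO | starting material
2 | tert-butyl{[(3S)-3,7-dimethyloct-6-en-1-yl]oxy}dimethylsilane | C[C@@H](CCC=C(C)C)CCO[Si](C)(C)C(C)(C)C | intermediate
3 | secondary ozonide, 3-[(3S)-5-[(tert-butyldimethylsilyl)oxy]-3-methylpentyl]-5,5-dimethyl-1,2,4-trioxolane | C[C@@H](CCC1OOC(C)(C)O1)CCO[Si](C)(C)C(C)(C)C | intermediate (not isolated)
4 | (4S)-6-[(tert-butyldimethylsilyl)oxy]-4-methylhexanal | C[C@@H](CCC=O)CCO[Si](C)(C)C(C)(C)C | intermediate
5 | crotylmagnesium chloride (but-2-enylmagnesium chloride, commercial THF solution) | CC=CC[Mg]Cl | starting material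
6 | (7S)-9-[(tert-butyldimethylsilyl)oxy]-3,7-dimethylnon-1-en-4-ol, mixture at C3 and C4 | C[C@@H](CCC(O)C(C)C=C)CCO[Si](C)(C)C(C)(C)C | intermediate
7 | (7S)-9-[(tert-butyldimethylsilyl)oxy]-3,7-dimethylnon-1-en-4-one, both C3 epimers | C[C@@H](CCC(=O)C(C)C=C)CCO[Si](C)(C)C(C)(C)C | intermediate
8 | (8S)-10-[(tert-butyldimethylsilyl)oxy]-4,8-dimethyl-5-oxodecanal, both C4 epimers | C[C@@H](CCC(=O)C(C)CCC=O)CCO[Si](C)(C)C(C)(C)C | intermediate
9 | 3-methylbuta-1,2-diene (1,1-dimethylallene) | CC(C)=C=C | starting material
10 | (3S,10S)-1-[(tert-butyldimethylsilyl)oxy]-10-hydroxy-3,7,11,11-tetramethyltridec-12-en-6-one, both C7 epimers | C[C@@H](CCC(=O)C(C)CC[C@H](O)C(C)(C)C=C)CCO[Si](C)(C)C(C)(C)C | intermediate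
11 | (3S,10S)-1-[(tert-butyldimethylsilyl)oxy]-10-methoxy-3,7,11,11-tetramethyltridec-12-en-6-one, both C7 epimers | C[C@@H](CCC(=O)C(C)CC[C@H](OC)C(C)(C)C=C)CCO[Si](C)(C)C(C)(C)C | intermediate
12 | pent-1-en-3-one (ethyl vinyl ketone) | CCC(=O)C=C | starting material
13 | (4E,7S,14S)-16-[(tert-butyldimethylsilyl)oxy]-7-methoxy-6,6,10,14-tetramethylhexadec-4-ene-3,11-dione, both C10 epimers | C[C@@H](CCC(=O)C(C)CC[C@H](OC)C(C)(C)/C=C/C(=O)CC)CCO[Si](C)(C)C(C)(C)C | intermediate
14 | ring A diketone, (4S)-6-[(tert-butyldimethylsilyl)oxy]-1-[(1S,2S,4S)-4-methoxy-1,3,3-trimethyl-2-(2-oxobutyl)cyclohexyl]-4-methylhexan-1-one (3β-OMe, 5α-H, 10β-Me in labdane terms) | CO[C@H]1CC[C@](C)(C(=O)CC[C@H](C)CCO[Si](C)(C)C(C)(C)C)[C@@H](CC(=O)CC)C1(C)C | intermediate (not isolated)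
15 | (3S,5R,10S,13S)-15-[(tert-butyldimethylsilyl)oxy]-3-methoxylabd-8-en-7-one | CO[C@H]1CC[C@]2(C)C(CC[C@H](C)CCO[Si](C)(C)C(C)(C)C)=C(C)C(=O)C[C@H]2C1(C)C | intermediate
16 | (3S,5R,7S,10S,13S)-15-[(tert-butyldimethylsilyl)oxy]-3-methoxylabd-8-en-7-ol | CO[C@H]1CC[C@]2(C)C(CC[C@H](C)CCO[Si](C)(C)C(C)(C)C)=C(C)[C@@H](O)C[C@H]2C1(C)C | intermediate
17 | (3S,5R,7S,10S,13S)-3-methoxylabd-8-ene-7,15-diol | CO[C@H]1CC[C@]2(C)C(CC[C@H](C)CCO)=C(C)[C@@H](O)C[C@H]2C1(C)C | intermediate
18 | (3S,5R,7S,10S,13S)-3-methoxylabd-8-ene-7,15-diyl diacetate | CO[C@H]1CC[C@]2(C)C(CC[C@H](C)CCOC(C)=O)=C(C)[C@@H](OC(C)=O)C[C@H]2C1(C)C | target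

**Step count and risks**
Total step count: 12. Longest linear sequence: 12 steps, from 1 to 18.

Steps most likely to fail:

Step 9. The 1,3-induction from the small C3 methoxy group may give poor facial selectivity at C5. Retro-Michael equilibration may erode the trans ring fusion. Alkoxide-mediated aldol of 14 may leak into closure of C11 onto C7 before the amine stage. Fallback: catalyst control in place of substrate control for the ring A closure. Setting out from 13, the Michael stage would be run under Brønsted-acid enol catalysis with a chiral BINOL-derived phosphoric acid (TRIP, the antipode matched to C3; toluene, 50 °C). This reaction type is established for the intermolecular addition of α-branched ketones to enones with formation of a quaternary stereocenter. The acid enolises the C9 ketone towards C10 and holds enol and enone in one hydrogen-bonded array. No free enolate is formed, so base-mediated aldol cannot intervene. Pyrrolidine and acetic acid are then added as in step 9, and the route is rejoined at 15 by way of 14 without any new compound.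

Step 6. Carbonate-induced intramolecular aldol condensation of the 1,5-keto aldehyde (C11 onto C3) and slow transfer hydrogenation of the C9 ketone may consume 8 before the prenylation. Fallback: reagent control under neutral conditions at low temperature. Setting out from 8, the reverse prenylation would use stoichiometric diisopinocampheyl(3-methylbut-2-enyl)borane of the (−)-α-pinene series, made from the corresponding diisopinocampheylborane and 9 (Et2O, −78 °C; ethanolamine work-up). The antipode is assigned by analogy with the allyl reagent. This borane adds to aldehydes and not to ketones through a closed six-membered transition state and should give the same 10S alcohol. The route is rejoined at 10 without any new compound.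

Step 5. Rhodium hydride may walk the terminal alkene of the β,γ-unsaturated ketone into conjugation with the C9 carbonyl, and some branched aldehyde may form. Fallback: build the C1–C2 bond by cycloaddition instead of adding C3 by carbonylation. Setting out from 4, addition of isopropenylmagnesium bromide (THF, −78 °C) would give the allylic alcohol (6S)-8-[(tert-butyldimethylsilyl)oxy]-2,6-dimethyloct-1-en-3-ol F1. Dess–Martin oxidation would give the isopropenyl ketone (6S)-8-[(tert-butyldimethylsilyl)oxy]-2,6-dimethyloct-1-en-3-one F2. An inverse-electron-demand hetero-Diels–Alder reaction of F2, acting as 1-oxadiene, with ethyl vinyl ether (Yb(fod)3, neat, 50 °C) would give 2-ethoxy-5-methyl-6-[(3S)-5-[(tert-butyldimethylsilyl)oxy]-3-methylpentyl]-3,4-dihydro-2H-pyran F3. Mild hydrolysis of the enol ether acetal (PPTS, acetone/H2O, rt) would release keto aldehyde 8, where the route is rejoined.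

**Further compounds**
F0 | step 9 | none | none
F0 | step 6 | none | none
F1 | step 5 | (6S)-8-[(tert-butyldimethylsilyl)oxy]-2,6-dimethyloct-1-en-3-ol (both C3 epimers) | C[C@@H](CCC(O)C(C)=C)CCO[Si](C)(C)C(C)(C)C
F2 | step 5 | (6S)-8-[(tert-butyldimethylsilyl)oxy]-2,6-dimethyloct-1-en-3-one | C[C@@H](CCC(=O)C(C)=C)CCO[Si](C)(C)C(C)(C)C
F3 | step 5 | 2-ethoxy-5-methyl-6-[(3S)-5-[(tert-butyldimethylsilyl)oxy]-3-methylpentyl]-3,4-dihydro-2H-pyran (both acetal epimers) | CCOC1CCC(C)=C(CC[C@H](C)CCO[Si](C)(C)C(C)(C)C)O1
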